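The side chain is cut at the C6'–C7' single bond, where the CH2CH2 spacer of the 1,5-diene C3'=C4'/C7'=C8' meets the vinylic CH. The union is done in one flask. 9-BBN converts the terminal vinyl group (C5'=C6') of a chromene-bearing (E)-1,3-diene into a C6' homoallylborane, and palladium couples it with (E)-1-iodo-2,6-dimethylhepta-1,5-diene with retention. The step exploits the methyl branch at C8' (alkyne methylalumination sets E). It also exploits the shielding of C3=C4 of the 2H-pyran ring by quaternary C2 and the benzene ring. C2 (S) comes from Sharpless epoxidation of geraniol. The pyran ring closes by O1–C8a coupling, so the C2–O bond is never broken.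

Key step: step 14

Remark: the chromene is numbered O1, C2, C3, C4, C4a, C5–C8, C8a and the side chain C1' (on C2) to C13'. Read from the SMILES, C2 is S (O1 > C3 > C1' > CH3). From 13 onward the 2H-chromenes are kept away from UV light and strong acid, because electrocyclic ring opening or ionisation at C2 would erode the optical purity.

Step 1
Reactants: 1 4-amino-3-methylphenol
Product: 2 2-methyl-4-(triisopropylsilyloxy)aniline
Conditions: TIPSCl, imidazole, DMF, 0 °C to rt
Reagents that add atoms: triisopropylsilyl chloride, CC(C)[Si](Cl)(C(C)C)C(C)C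
Why: Imidazole-promoted silylation of a phenol (silyl ether protection) is O-selective because any N-silyl species is hydrolysed on work-up, and the bulky TIPS ether should outlast the basic and oxidative steps that follow.

Step 2
Reactants: 2 2-methyl-4-(triisopropylsilyloxy)aniline
Product: 3 2-iodo-6-methyl-4-(triisopropylsilyloxy)aniline
Conditions: NIS, MeCN, 0 °C, dark
Reagents that add atoms: N-iodosuccinimide, O=C1CCC(=O)N1I
Why: Electrophilic aromatic iodination is directed by the amino group, the strongest donor on the ring, to its only free ortho position, the para position being blocked by the silyloxy group.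

Step 3
Reactants: 3 2-iodo-6-methyl-4-(triisopropylsilyloxy)aniline
Product: 5 (4-bromo-3-iodo-5-methylphenoxy)triisopropylsilane, via arenediazonium bromide 4 (not isolated)
Conditions: t-BuONO, CuBr2, MeCN, 0 to 60 °C
Reagents that add atoms: copper dibromide CuBr2, [Cu+2].[Br-].[Br-]
Why: Sandmeyer bromination under aprotic diazotisation swaps the amino group for bromine exactly between the iodine and the methyl group, a pattern that direct halogenation cannot give, and leaves the C–I bond and the silyl ether alone.

Step 4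
Reactants: 6 geraniol
Product: 7 (2S,3S)-2,3-epoxygeraniol
Conditions: Ti(OiPr)4 (cat.), L-(+)-diisopropyl tartrate (cat.), t-BuOOH, 4 Å MS, CH2Cl2, −20 °C
Reagents that add atoms: tert-butyl hydroperoxide, CC(C)(C)OO
Why: Sharpless asymmetric epoxidation is hydroxyl-directed, so only the allylic C2=C3 olefin reacts, and the titanium complex of the L-(+)-tartrate delivers oxygen to the face that gives the (2S,3S)-epoxide, whose tertiary C–O carbon becomes C2 of the target.

Step 5
Reactants: 7 (2S,3S)-2,3-epoxygeraniol
Product: 8 (2S,3R)-3-(chloromethyl)-2-methyl-2-(4-methylpent-3-en-1-yl)oxirane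
Conditions: PPh3, CCl4, NaHCO3, reflux
Reagents that add atoms: tetrachloromethane, ClC(Cl)(Cl)Cl
Why: Appel chlorination converts the primary alcohol by SN2 displacement under buffered neutral conditions that leave the acid-sensitive trisubstituted epoxide and both stereocentres untouched (the descriptor at the CH carbon changes only because chlorine raises the CIP rank of its neighbour).

Step 6
Reactants: 8 (2S,3R)-3-(chloromethyl)-2-methyl-2-(4-methylpent-3-en-1-yl)oxirane
Product: 10 (3S)-3,7-dimethyloct-6-en-1-yn-3-ol, via chlorovinyl carbinol 9 (not isolated)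
Conditions: n-BuLi (3.5 equiv), THF, −78 to −30 °C; aq NH4Cl
Reagents that add atoms: none
Why: In this base-induced double elimination of a 2,3-epoxy chloride, lithiation next to chlorine opens the epoxide by β-elimination to 9 and loss of HCl then gives the alkyne, and because the tertiary C–O bond is never broken the S configuration is retained.

Step 7
Reactants: 5 (4-bromo-3-iodo-5-methylphenoxy)triisopropylsilane + 10 (3S)-3,7-dimethyloct-6-en-1-yn-3-ol
Product: 11 (3S)-1-[2-bromo-3-methyl-5-(triisopropylsilyloxy)phenyl]-3,7-dimethyloct-6-en-1-yn-3-ol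
Conditions: Pd(PPh3)2Cl2 (cat.), CuI (cat.), Et3N, THF, rt
Reagents that add atoms: none
Why: Sonogashira coupling takes place only at the C–I bond, which undergoes oxidative addition far faster than the doubly ortho-substituted C–Br bond, and it tolerates the free tertiary alcohol.

Step 8
Reactants: 11 (3S)-1-[2-bromo-3-methyl-5-(triisopropylsilyloxy)phenyl]-3,7-dimethyloct-6-en-1-yn-3-ol
Product: 12 (1Z,3S)-1-[2-bromo-3-methyl-5-(triisopropylsilyloxy)phenyl]-3,7-dimethylocta-1,6-dien-3-ol
Conditions: H2 (1 atm), Pd/CaCO3 poisoned with Pb(OAc)2 (Lindlar catalyst), quinoline, EtOAc, rt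
Reagents that add atoms: none
Why: Lindlar semihydrogenation adds H2 syn to the alkyne on the poisoned palladium surface and gives the Z-olefin needed for ring closure, while the trisubstituted olefin and the aryl bromide are inert.

Step 9
Reactants: 12 (1Z,3S)-1-[2-bromo-3-methyl-5-(triisopropylsilyloxy)phenyl]-3,7-dimethylocta-1,6-dien-3-ol
Product: 13 (2S)-2,8-dimethyl-2-(4-methylpent-3-en-1-yl)-6-(triisopropylsilyloxy)-2H-chromene
Conditions: Pd(OAc)2 (cat.), tBuXPhos (cat.), Cs2CO3, toluene, 80 °C, dark
Reagents that add atoms: none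
Why: Intramolecular Buchwald–Hartwig-type C–O coupling (six-membered ring by O1–C8a bond formation) suits a tertiary alkoxide, which has no hydrogen on the carbinol carbon to lose, and since only the O–H and C–Br bonds are broken C2 keeps its S configuration.

Step 10
Reactants: 13 (2S)-2,8-dimethyl-2-(4-methylpent-3-en-1-yl)-6-(triisopropylsilyloxy)-2H-chromene
Product: 15 (2E)-5-[(2S)-2,8-dimethyl-6-(triisopropylsilyloxy)-2H-chromen-2-yl]-2-methylpent-2-enal, via allylic alcohol 14 (not isolated)
Conditions: SeO2 (cat.), t-BuOOH, salicylic acid (cat.), CH2Cl2, 0 °C to rt; then MnO2, CH2Cl2, rt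
Reagents that add atoms: selenium dioxide, O=[Se]=O; tert-butyl hydroperoxide, CC(C)(C)OO
Why: Selenium dioxide allylic oxidation (ene reaction then [2,3]-sigmatropic shift) picks the E-methyl group of the terminal gem-dimethyl olefin, the chromene C3=C4 bond has no allylic hydrogen, and MnO2 carries the allylic alcohol part of the crude mixture on to the enal.

Step 11
Reactants: 15 (2E)-5-[(2S)-2,8-dimethyl-6-(triisopropylsilyloxy)-2H-chromen-2-yl]-2-methylpent-2-enal
Product: 16 (2S)-2,8-dimethyl-2-[(3E)-4-methylhexa-3,5-dien-1-yl]-6-(triisopropylsilyloxy)-2H-chromene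
Conditions: Ph3PCH3Br, KOtBu, THF, 0 °C
Reagents that add atoms: methyltriphenylphosphonium bromide, C[P+](c1ccccc1)(c1ccccc1)c1ccccc1.[Br-]
Why: Wittig methylenation with the non-stabilised ylide adds 1,2 to the enal and turns CHO into the C5'=C6' vinyl group without touching the E-olefin or the silyl ether.

Step 12
Reactants: 17 6-methylhept-5-en-2-one
Product: 19 6-methylhept-5-en-1-yne, via enol phosphate 18 (not isolated)
Conditions: LDA, THF, −78 °C; ClP(O)(OEt)2, −78 °C to rt; then LDA (2.3 equiv), −78 °C to rt
Reagents that add atoms: none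
Why: Kinetic deprotonation at the methyl group, trapping as the enol phosphate and base-induced β-elimination of diethyl phosphate is the standard conversion of a methyl ketone into a terminal alkyne.

Step 13
Reactants: 19 6-methylhept-5-en-1-yne
Product: 21 (1E)-1-iodo-2,6-dimethylhepta-1,5-diene, via alkenylalane 20 (not isolated)
Conditions: AlMe3, Cp2ZrCl2 (cat.), CH2Cl2, 0 °C to rt; then I2, THF, −30 to 0 °C
Reagents that add atoms: trimethylaluminium, C[Al](C)C; iodine, II
Why: Negishi zirconium-catalysed methylalumination adds CH3 and Al syn across the terminal alkyne with aluminium on the terminal carbon, iodinolysis with retention gives the E-alkenyl iodide, and the trisubstituted olefin does not react.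

Step 14
Reactants: 16 (2S)-2,8-dimethyl-2-[(3E)-4-methylhexa-3,5-dien-1-yl]-6-(triisopropylsilyloxy)-2H-chromene + 21 (1E)-1-iodo-2,6-dimethylhepta-1,5-diene
Product: 23 (2S)-2,8-dimethyl-6-(triisopropylsilyloxy)-2-[(3E,7E)-4,8,12-trimethyltrideca-3,7,11-trien-1-yl]-2H-chromene, via B-alkyl borane 22 (not isolated)
Conditions: 9-BBN (1.1 equiv), THF, 0 °C to rt; then 21, Pd(dppf)Cl2·CH2Cl2 (cat.), AsPh3 (cat.), aq K3PO4, DMF, rt to 45 °C
Reagents that add atoms: none
Why: 9-BBN adds anti-Markovnikov to the monosubstituted C5'=C6' end of the conjugated diene and places boron on C6' to give the homoallylic borane 22; zerovalent palladium then inserts into the C–I bond of 21, the phosphate-activated borate passes the primary C6' alkyl group to palladium, and reductive elimination forms the C6'–C7' bond. The closest known reaction types are the monohydroboration of terminal 1,3-dienes with 9-BBN and the B-alkyl Suzuki–Miyaura coupling with alkenyl iodides. No ring is closed and no stereocentre is made, and C2 is a remote spectator. The E geometry at C7'=C8' is carried over because oxidative addition and reductive elimination at an alkenyl carbon go with retention, and C3'=C4' stays E because it takes no part. The site selectivity needed in 16 is secured by sterics: bulky 9-BBN prefers the only CH2= terminus, whereas C3'=C4' is trisubstituted and C3=C4 of the pyran ring is a cis-disubstituted styrene-type bond wedged between quaternary C2 and the benzene ring, and 21 is added only after the borane reagent is consumed. The wide bite angle of dppf speeds reductive elimination, so β-hydride elimination of the alkylpalladium species should not compete.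

Step 15
Reactants: 23 (2S)-2,8-dimethyl-6-(triisopropylsilyloxy)-2-[(3E,7E)-4,8,12-trimethyltrideca-3,7,11-trien-1-yl]-2H-chromene
Product: 24 (2S)-2,8-dimethyl-2-[(3E,7E)-4,8,12-trimethyltrideca-3,7,11-trien-1-yl]-2H-chromen-6-ol
Conditions: TBAF, AcOH, THF, 0 °C
Reagents that add atoms: none
Why: Fluoride-induced desilylation buffered with acetic acid frees the C6 phenol under conditions that cannot ionise the tertiary allylic C2–O1 bond or isomerise the olefins.

Compound list
1 | 4-amino-3-methylphenol | Cc1cc(O)ccc1N | starting material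
2 | 2-methyl-4-(triisopropylsilyloxy)aniline | Cc1cc(O[Si](C(C)C)(C(C)C)C(C)C)ccc1N | intermediate
3 | 2-iodo-6-methyl-4-(triisopropylsilyloxy)aniline | Cc1cc(O[Si](C(C)C)(C(C)C)C(C)C)cc(I)c1N | intermediate
4 | 2-iodo-6-methyl-4-(triisopropylsilyloxy)benzenediazonium bromide (formed in the flask) | Cc1cc(O[Si](C(C)C)(C(C)C)C(C)C)cc(I)c1[N+]#N.[Br-] | intermediate
5 | (4-bromo-3-iodo-5-methylphenoxy)triisopropylsilane | Cc1cc(O[Si](C(C)C)(C(C)C)C(C)C)cc(I)c1Br | intermediate
6 | geraniol, (2E)-3,7-dimethylocta-2,6-dien-1-ol | CC(C)=CCC/C(C)=C/CO | starting material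
7 | (2S,3S)-2,3-epoxygeraniol, [(2S,3S)-3-methyl-3-(4-methylpent-3-en-1-yl)oxiran-2-yl]methanol | CC(C)=CCC[C@]1(C)O[C@H]1CO | intermediate
8 | (2S,3R)-3-(chloromethyl)-2-methyl-2-(4-methylpent-3-en-1-yl)oxirane | CC(C)=CCC[C@]1(C)O[C@H]1CCl | intermediate
9 | (3S)-1-chloro-3,7-dimethylocta-1,6-dien-3-ol (present as lithium alkoxide, C1=C2 geometry not defined, formed in the flask) | CC(C)=CCC[C@](C)(O)C=CCl | intermediate
10 | (3S)-3,7-dimethyloct-6-en-1-yn-3-ol | CC(C)=CCC[C@](C)(O)C#C | intermediate
11 | (3S)-1-[2-bromo-3-methyl-5-(triisopropylsilyloxy)phenyl]-3,7-dimethyloct-6-en-1-yn-3-ol | CC(C)=CCC[C@](C)(O)C#Cc1cc(O[Si](C(C)C)(C(C)C)C(C)C)cc(C)c1Br | intermediate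
12 | (1Z,3S)-1-[2-bromo-3-methyl-5-(triisopropylsilyloxy)phenyl]-3,7-dimethylocta-1,6-dien-3-ol | CC(C)=CCC[C@](C)(O)/C=C\c1cc(O[Si](C(C)C)(C(C)C)C(C)C)cc(C)c1Br | intermediate
13 | (2S)-2,8-dimethyl-2-(4-methylpent-3-en-1-yl)-6-(triisopropylsilyloxy)-2H-chromene | CC(C)=CCC[C@@]1(C)C=Cc2cc(O[Si](C(C)C)(C(C)C)C(C)C)cc(C)c2O1 | intermediate
14 | (2E)-5-[(2S)-2,8-dimethyl-6-(triisopropylsilyloxy)-2H-chromen-2-yl]-2-methylpent-2-en-1-ol (formed in the flask) | OC/C(C)=C/CC[C@@]1(C)C=Cc2cc(O[Si](C(C)C)(C(C)C)C(C)C)cc(C)c2O1 | intermediate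
15 | (2E)-5-[(2S)-2,8-dimethyl-6-(triisopropylsilyloxy)-2H-chromen-2-yl]-2-methylpent-2-enal | O=C/C(C)=C/CC[C@@]1(C)C=Cc2cc(O[Si](C(C)C)(C(C)C)C(C)C)cc(C)c2O1 | intermediate
16 | (2S)-2,8-dimethyl-2-[(3E)-4-methylhexa-3,5-dien-1-yl]-6-(triisopropylsilyloxy)-2H-chromene | C=C/C(C)=C/CC[C@@]1(C)C=Cc2cc(O[Si](C(C)C)(C(C)C)C(C)C)cc(C)c2O1 | intermediate
17 | 6-methylhept-5-en-2-one | CC(C)=CCCC(C)=O | starting material
18 | diethyl 6-methylhepta-1,5-dien-2-yl phosphate (formed in the flask) | CC(C)=CCCC(=C)OP(=O)(OCC)OCC | intermediate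
19 | 6-methylhept-5-en-1-yne | CC(C)=CCCC#C | intermediate
20 | [(1E)-2,6-dimethylhepta-1,5-dien-1-yl]dimethylalane (formed in the flask) | CC(C)=CCC/C(C)=C/[Al](C)C | intermediate
21 | (1E)-1-iodo-2,6-dimethylhepta-1,5-diene | CC(C)=CCC/C(C)=C/I | intermediate
22 | 9-{(3E)-6-[(2S)-2,8-dimethyl-6-(triisopropylsilyloxy)-2H-chromen-2-yl]-3-methylhex-3-en-1-yl}-9-borabicyclo[3.3.1]nonane (formed in the flask) | B1(CC/C(C)=C/CC[C@@]2(C)C=Cc3cc(O[Si](C(C)C)(C(C)C)C(C)C)cc(C)c3O2)C2CCCC1CCC2 | intermediate
23 | (2S)-2,8-dimethyl-6-(triisopropylsilyloxy)-2-[(3E,7E)-4,8,12-trimethyltrideca-3,7,11-trien-1-yl]-2H-chromene | CC(C)=CCC/C(C)=C/CC/C(C)=C/CC[C@@]1(C)C=Cc2cc(O[Si](C(C)C)(C(C)C)C(C)C)cc(C)c2O1 | intermediate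
24 | (2S)-2,8-dimethyl-2-[(3E,7E)-4,8,12-trimethyltrideca-3,7,11-trien-1-yl]-2H-chromen-6-ol | CC(C)=CCC/C(C)=C/CC/C(C)=C/CC[C@@]1(C)C=Cc2cc(O)cc(C)c2O1 | target

Total step count: 15.
Longest linear sequence: 10 steps. It runs through steps 4, 5, 6, 7, 8, 9, 10, 11, 14 and 15 from geraniol. The arene branch through steps 1, 2 and 3 is equally long.

Steps most likely to fail

Step 14 (key step).
- **Risk:** the hydroboration may lose site selectivity, by a second addition to the diene or by attack at chromene C3=C4. The homoallyl group may also pass slowly from boron to palladium, so that protodeboronation and β-hydride elimination compete.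
- **Fallback:** it sets out from 14 (held back before the MnO2 treatment of step 10) and 21, and comes back at 23. It forms the same C6'–C7' bond without any hydroboration. Appel bromination of 14 (CBr4, PPh3, CH2Cl2, 0 °C) should give the allylic bromide F1. Deborylative alkylation of F1 with bis[(pinacolato)boryl]methane and NaOtBu in THF should bring in C6' and give the homoallylic pinacol boronate F2. Suzuki–Miyaura coupling of F2 with 21 (Pd(OAc)2, RuPhos, aq KOH, THF, 60 °C) should then give 23.

Step 9.
- **Risk:** oxidative addition into the doubly ortho-flanked C–Br bond needs heat. At that temperature, Z-to-E isomerisation of the styrenyl carbinol, ionisation of the tertiary allylic alcohol or reductive debromination may outrun C–O reductive elimination.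
- **Fallback:** it sets out from 7 and 5 and comes back at 13. The ring is closed on a saturated, non-ionisable tether, and the C3=C4 bond is introduced afterwards.
  - Iodination of 7 (I2, PPh3, imidazole, CH2Cl2, 0 °C) should give the epoxy iodide F3.
  - Zinc dust in refluxing ethanol should open F3 reductively to (S)-linalool F4, with the tertiary C–O bond intact.
  - 9-BBN should hydroborate the vinyl group of F4 to the B-alkyl borane F5.
  - F5 should couple at the C–I bond of 5 (Pd(dppf)Cl2·CH2Cl2, aq K3PO4, DMF) to give the saturated bromo carbinol F6.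
  - Palladium-catalysed C–O coupling of F6 (Pd(OAc)2, tBuXPhos, Cs2CO3, toluene) should give the chroman F7.
  - Dehydrogenation of F7 with DDQ in refluxing benzene (hydride loss from C4, which is activated by O1) should give 13.

Step 10.
- **Risk:** conversion may be low and over-oxidation may occur. Oxidation could also take place at the allylic C2' methylene or at the benzylic C8 methyl group, and the peroxide could attack the electron-rich chromene.
- **Fallback:** it sets out from 13 and comes back at 15. Allylic oxidation is replaced by olefin cross metathesis of the prenyl terminus of 13 with methacrolein (second-generation Hoveyda–Grubbs catalyst, CH2Cl2, 40 °C). This should exchange the isopropylidene end for the (E)-2-methylenal terminus in one operation. The hindered C3=C4 bond, next to quaternary C2, should stay out of the metathesis.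

Further compounds
F1 | step 14 | (2S)-2-[(3E)-5-bromo-4-methylpent-3-en-1-yl]-2,8-dimethyl-6-(triisopropylsilyloxy)-2H-chromene | BrC/C(C)=C/CC[C@@]1(C)C=Cc2cc(O[Si](C(C)C)(C(C)C)C(C)C)cc(C)c2O1
F2 | step 14 | 2-{(3E)-6-[(2S)-2,8-dimethyl-6-(triisopropylsilyloxy)-2H-chromen-2-yl]-3-methylhex-3-en-1-yl}-4,4,5,5-tetramethyl-1,3,2-dioxaborolane | CC1(C)OB(CC/C(C)=C/CC[C@@]2(C)C=Cc3cc(O[Si](C(C)C)(C(C)C)C(C)C)cc(C)c3O2)OC1(C)C
F3 | step 9 | (2S,3R)-3-(iodomethyl)-2-methyl-2-(4-methylpent-3-en-1-yl)oxirane | CC(C)=CCC[C@]1(C)O[C@H]1CI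
F4 | step 9 | (S)-linalool, (3S)-3,7-dimethylocta-1,6-dien-3-ol | CC(C)=CCC[C@](C)(O)C=C
F5 | step 9 | (3R)-1-(9-borabicyclo[3.3.1]nonan-9-yl)-3,7-dimethyloct-6-en-3-ol | CC(C)=CCC[C@](C)(O)CCB1C2CCCC1CCC2
F6 | step 9 | (3S)-1-[2-bromo-3-methyl-5-(triisopropylsilyloxy)phenyl]-3,7-dimethyloct-6-en-3-ol | CC(C)=CCC[C@](C)(O)CCc1cc(O[Si](C(C)C)(C(C)C)C(C)C)cc(C)c1Br
F7 | step 9 | (2S)-2,8-dimethyl-2-(4-methylpent-3-en-1-yl)-6-(triisopropylsilyloxy)chroman | CC(C)=CCC[C@@]1(C)CCc2cc(O[Si](C(C)C)(C(C)C)C(C)C)cc(C)c2O1
F0 | step 10 | none | none
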